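**Retrosynthetic overview**

1. The strategy rests on C6 of the 1,2-dioxane (ring O1–O2–C3–C4–C5–C6): it is a mixed methyl peroxyketal, i.e. a ketone carbon in disguise. Cutting O1–C6 and C6–OMe opens the ring to the (S)-γ-hydroperoxy ketone 22, which already carries the whole dienyne chain.
2. O2–C3 comes from SN2 inversion of the (R)-mesylate 18 (ketone masked as dimethyl ketal) by a monoprotected hydroperoxide anion.
3. C4–C5 comes from the azaenolate of methyl ketone hydrazone 9 opening the (S)-epoxide 13 (from but-3-en-1-ol, kinetic resolution).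
4. The sp–sp2 bond of the enyne comes from Sonogashira coupling of hept-6-yn-2-one 4 (from hex-5-ynoic acid) with (E)-iodoalkene 7 (from dec-9-en-1-ol).
5. Ring order: the only ring, the 1,2-dioxane, is closed in step 16; afterwards the silyloxyethyl arm on C3 is oxidised to the methyl acetate arm.

Key step: step 16

Remark: 22 is written as the open hydroperoxy ketone; it should equilibrate with its ring tautomer 23 as soon as it forms, and this mixture is what enters step 16.

**Route**

Step 1
Reactants: 1 hex-5-ynoic acid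
Product: 3 N-methoxy-N-methylhex-5-ynamide, via acyl imidazolide 2 (not isolated)
Conditions: CDI, CH2Cl2, rt; then MeNHOMe·HCl, rt
Reagents that add atoms: N,O-dimethylhydroxylamine hydrochloride, CNOC.Cl
Why: Carbonyldiimidazole amide coupling activates the acid and the amine salt then gives the Weinreb amide, with the terminal alkyne untouched.

Step 2
Reactants: 3 N-methoxy-N-methylhex-5-ynamide
Product: 4 hept-6-yn-2-one
Conditions: MeMgBr (2.3 equiv), THF, 0 °C; then 1 M HCl
Reagents that add atoms: methylmagnesium bromide, C[Mg]Br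
Why: Weinreb ketone synthesis, in which one equivalent of Grignard reagent is spent on the acetylenic C–H and the next adds only once to the N-methoxy-N-methyl amide, so the methyl ketone and not the tertiary alcohol should result.

Step 3
Reactants: 5 dec-9-en-1-ol
Product: 6 dec-9-enal
Conditions: TEMPO (10 mol %), PhI(OAc)2, CH2Cl2, rt
Reagents that add atoms: none
Why: TEMPO-catalysed oxidation with a hypervalent iodine co-oxidant stops at the aldehyde in the absence of water and leaves the terminal alkene alone.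

Step 4
Reactants: 6 dec-9-enal
Product: 7 (1E)-1-iodoundeca-1,10-diene
Conditions: CrCl2, CHI3, 1,4-dioxane–THF (6:1), 0 °C to rt
Reagents that add atoms: iodoform, IC(I)I
Why: Takai olefination with divalent chromium and iodoform homologates the aldehyde to the iodoalkene, and the dioxane-rich medium should favour the E isomer.

Step 5
Reactants: 4 hept-6-yn-2-one; 7 (1E)-1-iodoundeca-1,10-diene
Product: 8 (8E)-octadeca-8,17-dien-6-yn-2-one
Conditions: PdCl2(PPh3)2 (3 mol %), CuI (copper iodide, 6 mol %), Et3N, THF, rt, degassed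
Reagents that add atoms: none
Why: Sonogashira coupling of an alkenyl iodide with a terminal alkyne proceeds with retention of the alkene geometry and tolerates the methyl ketone and the remote vinyl group.

Step 6
Reactants: 8 (8E)-octadeca-8,17-dien-6-yn-2-one
Product: 9 (8E)-octadeca-8,17-dien-6-yn-2-one N,N-dimethylhydrazone
Conditions: Me2NNH2, AcOH (cat.), EtOH, 60 °C
Reagents that add atoms: 1,1-dimethylhydrazine, CN(C)N
Why: Hydrazone condensation converts the ketone into the N,N-dimethylhydrazone, the form that allows regioselective metalation at the methyl group.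

Step 7
Reactants: 10 but-3-en-1-ol
Product: 11 (but-3-en-1-yloxy)(tert-butyl)diphenylsilane
Conditions: TBDPSCl, imidazole, CH2Cl2, 0 °C to rt
Reagents that add atoms: tert-butyl(chloro)diphenylsilane, CC(C)(C)[Si](Cl)(c1ccccc1)c1ccccc1
Why: Silylation of the primary alcohol installs a silyl ether that should survive strong base, peroxide anion and catalytic acid in the later steps.

Step 8
Reactants: 11 (but-3-en-1-yloxy)(tert-butyl)diphenylsilane
Product: 12 rac-tert-butyl[2-(oxiran-2-yl)ethoxy]diphenylsilane
Conditions: mCPBA, CH2Cl2, 0 °C to rt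
Reagents that add atoms: meta-chloroperoxybenzoic acid, O=C(OO)c1cccc(Cl)c1
Why: Prilezhaev epoxidation of the only alkene present gives the racemic terminal epoxide.

Step 9
Reactants: 12 rac-tert-butyl[2-(oxiran-2-yl)ethoxy]diphenylsilane
Product: 13 tert-butyl{2-[(2S)-oxiran-2-yl]ethoxy}diphenylsilane
Conditions: (S,S)-N,N'-bis(3,5-di-tert-butylsalicylidene)cyclohexane-1,2-diamine cobalt acetate, (salen)Co(OAc), trivalent cobalt (0.5 mol %), H2O (0.55 equiv), THF, 0 °C to rt
Reagents that add atoms: none
Why: Jacobsen hydrolytic kinetic resolution, in which the (S,S) catalyst should hydrolyse the (R)-epoxide much faster, as with simple alkyl oxiranes, so that unreacted (S)-13 is recovered in high enantiomeric purity (sense to be checked by optical rotation) and supplies C3 of the target.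

Step 10
Reactants: 9 (8E)-octadeca-8,17-dien-6-yn-2-one N,N-dimethylhydrazone; 13 tert-butyl{2-[(2S)-oxiran-2-yl]ethoxy}diphenylsilane
Product: 16 (3R,12E)-1-[(tert-butyldiphenylsilyl)oxy]-3-hydroxydocosa-12,21-dien-10-yn-6-one, via lithium azaenolate 14 (not isolated), via hydroxy hydrazone 15 (not isolated)
Conditions: LiN(iPr)2, THF, −78 to 0 °C; 13, 0 °C to rt; H2O; then sat. aq. (CO2H)2, Et2O, rt
Reagents that add atoms: water, O
Why: Corey–Enders hydrazone alkylation, in which kinetic deprotonation occurs at the methyl group, the azaenolate opens the epoxide at its CH2 terminus so the carbinol centre is untouched (it becomes R only through a priority change), and two-phase oxalic acid hydrolysis returns the ketone.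

Step 11
Reactants: 16 (3R,12E)-1-[(tert-butyldiphenylsilyl)oxy]-3-hydroxydocosa-12,21-dien-10-yn-6-one
Product: 17 (3R,12E)-1-[(tert-butyldiphenylsilyl)oxy]-6-oxodocosa-12,21-dien-10-yn-3-yl methanesulfonate
Conditions: MsCl, Et3N, CH2Cl2, −20 °C; used without chromatography
Reagents that add atoms: methanesulfonyl chloride, CS(=O)(=O)Cl
Why: Sulfonylation of the secondary alcohol of the predominantly open-chain γ-hydroxy ketone is fast at low temperature and leaves the C3 configuration unchanged.

Step 12
Reactants: 17 (3R,12E)-1-[(tert-butyldiphenylsilyl)oxy]-6-oxodocosa-12,21-dien-10-yn-3-yl methanesulfonate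
Product: 18 (3R,12E)-1-[(tert-butyldiphenylsilyl)oxy]-6,6-dimethoxydocosa-12,21-dien-10-yn-3-yl methanesulfonate
Conditions: MeOSiMe3 (3 equiv), Me3SiOTf (5 mol %), CH2Cl2, −78 °C; pyridine quench
Reagents that add atoms: methoxytrimethylsilane, CO[Si](C)(C)C
Why: Noyori acetalisation masks the ketone under aprotic conditions at −78 °C, where the mesylate and silyl ether should be inert; the mask is needed because a free ketone would enolise and close onto the mesylate under the base of step 14.

Step 13
Reactants: 19 2,3-dimethylbut-2-ene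
Product: 20 2-methoxyprop-2-yl hydroperoxide
Conditions: O3, MeOH–CH2Cl2, −78 °C
Reagents that add atoms: ozone, [O-][O+]=O; methanol, CO
Why: Criegee ozonolysis of a tetrasubstituted alkene in methanol gives the α-methoxy hydroperoxide, a monoprotected form of hydrogen peroxide.

Step 14
Reactants: 18 (3R,12E)-1-[(tert-butyldiphenylsilyl)oxy]-6,6-dimethoxydocosa-12,21-dien-10-yn-3-yl methanesulfonate; 20 2-methoxyprop-2-yl hydroperoxide
Product: 21 (3S,12E)-1-[(tert-butyldiphenylsilyl)oxy]-6,6-dimethoxy-3-[(2-methoxypropan-2-yl)peroxy]docosa-12,21-dien-10-yne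
Conditions: CsOH·H2O, DMF, 0 °C to rt (20 in excess over base)
Reagents that add atoms: none
Why: SN2 displacement of a secondary sulfonate by a hydroperoxide anion in a dipolar aprotic solvent should proceed with inversion, turning the (R)-mesylate into the (S)-peroxide at C3, and the peroxide arrives protected so that no base-sensitive free hydroperoxide is present.

Step 15
Reactants: 21 (3S,12E)-1-[(tert-butyldiphenylsilyl)oxy]-6,6-dimethoxy-3-[(2-methoxypropan-2-yl)peroxy]docosa-12,21-dien-10-yne
Product: 22 (3S,12E)-1-[(tert-butyldiphenylsilyl)oxy]-3-hydroperoxydocosa-12,21-dien-10-yn-6-one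
Conditions: AcOH–THF–H2O (3:1:1), rt
Reagents that add atoms: water, O
Why: Mild aqueous acid hydrolysis removes the acetone-derived peroxyketal and the dimethyl ketal, both far more labile than the silyl ether, and releases the hydroperoxide and the ketone without breaking the C3–O bond.

Step 16
Reactants: 22 (3S,12E)-1-[(tert-butyldiphenylsilyl)oxy]-3-hydroperoxydocosa-12,21-dien-10-yn-6-one
Product: 25 tert-butyl(2-{(3S,6R)-6-[(6E)-hexadeca-6,15-dien-4-yn-1-yl]-6-methoxy-1,2-dioxan-3-yl}ethoxy)diphenylsilane, via ring hemiperketal 23 (not isolated), via peroxycarbenium ion 24 (not isolated)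
Conditions: TsOH·H2O (10 mol %), MeOH, 0 °C to rt; then NaHCO3
Reagents that add atoms: methanol, CO
Why: The hydroperoxide oxygen adds to the acid-activated C6 ketone by 6-exo-trig attack to form O1–C6 and the six-membered hemiperketal 23, loss of water gives the cyclic peroxycarbenium ion 24, and solvent methanol captures it to form C6–OMe. The reaction type is the known acid-catalysed peroxyketalisation of γ-hydroperoxy ketones (1,2-dioxan-3-ols) to 3-alkoxy-1,2-dioxanes. Every stage is reversible, so the new stereocentre C6 is set under thermodynamic control: with the C3 arm equatorial in the chair, the isomer with axial methoxy (anomeric stabilisation by O1) and equatorial chain should predominate, which is 6R, with methoxy cis to the C3 arm and the two carbon substituents trans. C3 takes no part in bond breaking and keeps its S configuration. The step needs the cyclic peroxyketal to win over the open dimethyl ketal and over the C6 epimer, which the 1,4-placement of hydroperoxide and ketone and the fixed C3 centre secure; the dienyne chain and silyl ether should be inert to catalytic sulfonic acid, and any C6 epimer can be resubjected.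

Step 17
Reactants: 25 tert-butyl(2-{(3S,6R)-6-[(6E)-hexadeca-6,15-dien-4-yn-1-yl]-6-methoxy-1,2-dioxan-3-yl}ethoxy)diphenylsilane
Product: 26 2-{(3S,6R)-6-[(6E)-hexadeca-6,15-dien-4-yn-1-yl]-6-methoxy-1,2-dioxan-3-yl}ethan-1-ol
Conditions: Bu4NF, AcOH (1:1), THF, 0 °C to rt
Reagents that add atoms: none
Why: Fluoride-mediated desilylation buffered with acetic acid frees the primary alcohol while avoiding base-induced Kornblum–DeLaMare fragmentation of the peroxide.

Step 18
Reactants: 26 2-{(3S,6R)-6-[(6E)-hexadeca-6,15-dien-4-yn-1-yl]-6-methoxy-1,2-dioxan-3-yl}ethan-1-ol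
Product: 28 2-{(3S,6R)-6-[(6E)-hexadeca-6,15-dien-4-yn-1-yl]-6-methoxy-1,2-dioxan-3-yl}acetic acid, via aldehyde 27 (not isolated)
Conditions: TEMPO (20 mol %), PhI(OAc)2 (2.5 equiv), MeCN–pH 7 phosphate buffer (1:1), rt
Reagents that add atoms: water, O
Why: TEMPO/hypervalent iodine oxidation in buffered water takes the primary alcohol through the aldehyde to the carboxylic acid near neutral pH and is inert towards the alkenes, the alkyne and the dialkyl peroxide.

Step 19
Reactants: 28 2-{(3S,6R)-6-[(6E)-hexadeca-6,15-dien-4-yn-1-yl]-6-methoxy-1,2-dioxan-3-yl}acetic acid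
Product: 29 methyl 2-{(3S,6R)-6-[(6E)-hexadeca-6,15-dien-4-yn-1-yl]-6-methoxy-1,2-dioxan-3-yl}acetate
Conditions: Me3SiCHN2, MeOH–toluene (1:4), 0 °C
Reagents that add atoms: (trimethylsilyl)diazomethane, C[Si](C)(C)C=[N+]=[N-]
Why: Diazoalkane esterification is fast and neutral, so neither the peroxyketal nor the β-peroxy ester is exposed to acid or base.

**Compound list**

1 | hex-5-ynoic acid | C#CCCCC(=O)O | starting material
2 | 1-(1H-imidazol-1-yl)hex-5-yn-1-one (acyl imidazolide) | C#CCCCC(=O)n1ccnc1 | intermediate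
3 | N-methoxy-N-methylhex-5-ynamide | C#CCCCC(=O)N(C)OC | intermediate
4 | hept-6-yn-2-one | C#CCCCC(C)=O | intermediate
5 | dec-9-en-1-ol | C=CCCCCCCCCO | starting material
6 | dec-9-enal | C=CCCCCCCCC=O | intermediate
7 | (1E)-1-iodoundeca-1,10-diene | C=CCCCCCCC/C=C/I | intermediate
8 | (8E)-octadeca-8,17-dien-6-yn-2-one | C=CCCCCCCC/C=C/C#CCCCC(C)=O | intermediate
9 | (8E)-octadeca-8,17-dien-6-yn-2-one N,N-dimethylhydrazone | C=CCCCCCCC/C=C/C#CCCCC(C)=NN(C)C | intermediate
10 | but-3-en-1-ol | C=CCCO | starting material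
11 | (but-3-en-1-yloxy)(tert-butyl)diphenylsilane | C=CCCO[Si](c1ccccc1)(c1ccccc1)C(C)(C)C | intermediate
12 | rac-tert-butyl[2-(oxiran-2-yl)ethoxy]diphenylsilane | C1OC1CCO[Si](c2ccccc2)(c2ccccc2)C(C)(C)C | intermediate
13 | tert-butyl{2-[(2S)-oxiran-2-yl]ethoxy}diphenylsilane | C1[C@H](CCO[Si](c2ccccc2)(c2ccccc2)C(C)(C)C)O1 | intermediate
14 | lithium azaenolate of 9 (metalated at the former methyl carbon) | C=CCCCCCCC/C=C/C#CCCCC(=C)N([Li])N(C)C | intermediate
15 | (3R,12E)-1-[(tert-butyldiphenylsilyl)oxy]-3-hydroxydocosa-12,21-dien-10-yn-6-one N,N-dimethylhydrazone | C=CCCCCCCC/C=C/C#CCCCC(=NN(C)C)CC[C@H](CCO[Si](c1ccccc1)(c1ccccc1)C(C)(C)C)O | intermediate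
16 | (3R,12E)-1-[(tert-butyldiphenylsilyl)oxy]-3-hydroxydocosa-12,21-dien-10-yn-6-one | C=CCCCCCCC/C=C/C#CCCCC(=O)CC[C@H](CCO[Si](c1ccccc1)(c1ccccc1)C(C)(C)C)O | intermediate
17 | (3R,12E)-1-[(tert-butyldiphenylsilyl)oxy]-6-oxodocosa-12,21-dien-10-yn-3-yl methanesulfonate | C=CCCCCCCC/C=C/C#CCCCC(=O)CC[C@H](CCO[Si](c1ccccc1)(c1ccccc1)C(C)(C)C)OS(C)(=O)=O | intermediate
18 | (3R,12E)-1-[(tert-butyldiphenylsilyl)oxy]-6,6-dimethoxydocosa-12,21-dien-10-yn-3-yl methanesulfonate | C=CCCCCCCC/C=C/C#CCCCC(OC)(OC)CC[C@H](CCO[Si](c1ccccc1)(c1ccccc1)C(C)(C)C)OS(C)(=O)=O | intermediate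
19 | 2,3-dimethylbut-2-ene | CC(C)=C(C)C | starting material
20 | 2-methoxyprop-2-yl hydroperoxide | COC(C)(C)OO | intermediate
21 | (3S,12E)-1-[(tert-butyldiphenylsilyl)oxy]-6,6-dimethoxy-3-[(2-methoxypropan-2-yl)peroxy]docosa-12,21-dien-10-yne | C=CCCCCCCC/C=C/C#CCCCC(OC)(OC)CC[C@@H](CCO[Si](c1ccccc1)(c1ccccc1)C(C)(C)C)OOC(C)(C)OC | intermediate
22 | (3S,12E)-1-[(tert-butyldiphenylsilyl)oxy]-3-hydroperoxydocosa-12,21-dien-10-yn-6-one | C=CCCCCCCC/C=C/C#CCCCC(=O)CC[C@@H](CCO[Si](c1ccccc1)(c1ccccc1)C(C)(C)C)OO | intermediate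
23 | ring hemiperketal: 1,2-dioxane with OH and the (6E)-hexadeca-6,15-dien-4-yn-1-yl chain on C6 and the 2-(tert-butyldiphenylsilyloxy)ethyl arm on C3 (3S; both C6 epimers) | C=CCCCCCCC/C=C/C#CCCCC1(O)CC[C@@H](CCO[Si](c2ccccc2)(c2ccccc2)C(C)(C)C)OO1 | intermediate
24 | cyclic peroxycarbenium ion (C6=O1 cation of the same 1,2-dioxane, 3S) | C=CCCCCCCC/C=C/C#CCCCC1=[O+]O[C@H](CCO[Si](c2ccccc2)(c2ccccc2)C(C)(C)C)CC1 | intermediate
25 | tert-butyl(2-{(3S,6R)-6-[(6E)-hexadeca-6,15-dien-4-yn-1-yl]-6-methoxy-1,2-dioxan-3-yl}ethoxy)diphenylsilane | C=CCCCCCCC/C=C/C#CCCC[C@]1(OC)CC[C@@H](CCO[Si](c2ccccc2)(c2ccccc2)C(C)(C)C)OO1 | intermediate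
26 | 2-{(3S,6R)-6-[(6E)-hexadeca-6,15-dien-4-yn-1-yl]-6-methoxy-1,2-dioxan-3-yl}ethan-1-ol | C=CCCCCCCC/C=C/C#CCCC[C@]1(OC)CC[C@@H](CCO)OO1 | intermediate
27 | 2-{(3S,6R)-6-[(6E)-hexadeca-6,15-dien-4-yn-1-yl]-6-methoxy-1,2-dioxan-3-yl}acetaldehyde | C=CCCCCCCC/C=C/C#CCCC[C@]1(OC)CC[C@@H](CC=O)OO1 | intermediate
28 | 2-{(3S,6R)-6-[(6E)-hexadeca-6,15-dien-4-yn-1-yl]-6-methoxy-1,2-dioxan-3-yl}acetic acid | C=CCCCCCCC/C=C/C#CCCC[C@]1(OC)CC[C@@H](CC(=O)O)OO1 | intermediate
29 | methyl 2-{(3S,6R)-6-[(6E)-hexadeca-6,15-dien-4-yn-1-yl]-6-methoxy-1,2-dioxan-3-yl}acetate | C=CCCCCCCC/C=C/C#CCCC[C@]1(OC)CC[C@@H](CC(=O)OC)OO1 | target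

**Step count**

Total: 19 steps (18 on the way to the target and one, step 13, for the peroxide reagent).
Longest linear sequence: 13 steps (1, 2, 5, 6, 10, 11, 12, 14, 15, 16, 17, 18, 19 from hex-5-ynoic acid; the same length from dec-9-en-1-ol through steps 3 and 4).

**Steps most likely to fail**

Step 14. Elimination of the secondary mesylate, or intramolecular attack on it by a ketal oxygen, may outrun the bimolecular substitution; substitution passing through such an oxonium ion would also erode the inversion. The fallback keeps the same bond construction but changes how the electrophile is made, so that a far more reactive leaving group can be used cold. It sets out from 16. Acetylation (Ac2O, pyridine, DMAP) should give (3R,12E)-1-[(tert-butyldiphenylsilyl)oxy]-6-oxodocosa-12,21-dien-10-yn-3-yl acetate F1. Acetalisation as in step 12 (MeOSiMe3, cat. Me3SiOTf, −78 °C) should give the acetoxy dimethyl ketal F2, and methanolysis of the acetate (K2CO3, MeOH) the free (3R)-hydroxy dimethyl ketal F3. This alcohol is converted at −78 °C into the secondary triflate F4 (Tf2O, 2,6-lutidine, CH2Cl2) and added cold to the potassium salt of 20 (KOtBu, THF, −78 to 0 °C). Alkylation of hydroperoxide anions by secondary triflates is fast at low temperature and goes with inversion, so the fallback returns to the route at 21. This detour also avoids mesylating the hydroxy ketone and acetalising next to a sulfonate (steps 11 and 12).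

Step 16. The exchange may stall at the hemiperketal or open dimethyl ketal, the C6 epimers may not settle cleanly, or the acid may fragment the hydroperoxide or remove the silyl ether before closure. The fallback replaces thermodynamic ketal exchange by a two-stage substitution under kinetic control. It sets out from 22 (present as its ring tautomer 23). Acetylation of the hemiperketal hydroxyl (Ac2O, pyridine, DMAP, CH2Cl2, 0 °C) should give the 6-acetoxy-1,2-dioxane F5. Ionisation at −78 °C with Me3SiOTf in the presence of MeOSiMe3 in CH2Cl2 regenerates the peroxycarbenium ion 24 under aprotic conditions, and axial capture by the methoxy donor should give the same axial-methoxy isomer. The fallback returns to the route at 25.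

Step 4. Insufficient E selectivity in the chromium-mediated iodo-olefination would carry a Z-iodoalkene into the enyne, where it is hard to remove. The fallback sets out from 6 and makes the alkene geometry by syn addition instead. Homologation with the Ohira–Bestmann reagent (dimethyl (1-diazo-2-oxopropyl)phosphonate, K2CO3, MeOH) should give undec-1-en-10-yne F6. Hydrozirconation with one equivalent of Cp2Zr(H)Cl (THF, rt; the terminal alkyne reacts faster than the terminal alkene) followed by I2 should give only the (E)-iodoalkene. The fallback returns to the route at 7.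

**Further compounds**

F1 | step 14 | (3R,12E)-1-[(tert-butyldiphenylsilyl)oxy]-6-oxodocosa-12,21-dien-10-yn-3-yl acetate | C=CCCCCCCC/C=C/C#CCCCC(=O)CC[C@H](CCO[Si](c1ccccc1)(c1ccccc1)C(C)(C)C)OC(C)=O
F2 | step 14 | (3R,12E)-1-[(tert-butyldiphenylsilyl)oxy]-6,6-dimethoxydocosa-12,21-dien-10-yn-3-yl acetate | C=CCCCCCCC/C=C/C#CCCCC(OC)(OC)CC[C@H](CCO[Si](c1ccccc1)(c1ccccc1)C(C)(C)C)OC(C)=O
F3 | step 14 | (3R,12E)-1-[(tert-butyldiphenylsilyl)oxy]-6,6-dimethoxydocosa-12,21-dien-10-yn-3-ol | C=CCCCCCCC/C=C/C#CCCCC(OC)(OC)CC[C@H](CCO[Si](c1ccccc1)(c1ccccc1)C(C)(C)C)O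
F4 | step 14 | (3R,12E)-1-[(tert-butyldiphenylsilyl)oxy]-6,6-dimethoxydocosa-12,21-dien-10-yn-3-yl trifluoromethanesulfonate | C=CCCCCCCC/C=C/C#CCCCC(OC)(OC)CC[C@H](CCO[Si](c1ccccc1)(c1ccccc1)C(C)(C)C)OS(=O)(=O)C(F)(F)F
F5 | step 16 | 6-acetoxy-1,2-dioxane: acetate of hemiperketal 23 (3S; both C6 epimers) | C=CCCCCCCC/C=C/C#CCCCC1(OC(C)=O)CC[C@@H](CCO[Si](c2ccccc2)(c2ccccc2)C(C)(C)C)OO1
F6 | step 4 | undec-1-en-10-yne | C=CCCCCCCCC#C
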